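**Retrosynthetic overview**
- Pyran ring (ring B) is made last. O2–C1 and C1–C8a come from a one-carbon amide acetal, and C4–C4a from a Mukaiyama-type addition of the ring A enol to a masked 5-hydroxy-2-oxopentanal (4,5-dihydrofuran-2-carbaldehyde).
- Ring A and its only stereocentre (C7) come from a desymmetrising 1,2-acyl shift (α-ketol ring expansion) of achiral 2-acetyl-2-hydroxycyclopentane-1,3-dione. This is the proposed new step.
- That ketol comes from 2-acetylcyclopentane-1,3-dione, made from succinic anhydride and isopropenyl acetate.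
- Ring order: five-membered carbocycle, then six-membered ring A by ring expansion, then ring B.

Assumption: atom labels (C1 to C8a) follow the isochromene numbering of the target, the drawn enantiomer is 7S by CIP analysis, and the sense of induction in step 2 is not assigned in advance and must be checked.

**Route**

Step 1
Reactants: 1 succinic anhydride; 2 isopropenyl acetate
Product: 3 2-acetylcyclopentane-1,3-dione
Conditions: AlCl3 (2.1 equiv), ClCH2CH2Cl, rt then reflux; aq. HCl
Reagents that add atoms: none
Why: Lewis-acid C-acylation of the enol acetate by the anhydride followed by intramolecular Claisen-type acylation is the established one-flask synthesis of this enolised triketone (modest yield, cheap materials); no stereocentre is formed.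

Step 2
Reactants: 3 2-acetylcyclopentane-1,3-dione
Product: 5 (6S)-2,6-dihydroxy-6-methylcyclohex-2-ene-1,5-dione, via 2-acetyl-2-hydroxycyclopentane-1,3-dione 4 (not isolated)
Conditions: DMDO (1.1 equiv), acetone, −20 °C, then solvent exchange; Cu(OTf)2 (10 mol%), t-Bu-BOX (12 mol%, antipode chosen to give the 6S product), 4 Å MS, CH2Cl2, −20 °C → rt
Reagents that add atoms: dimethyldioxirane (DMDO), CC1(C)OO1
Why: Proposed new method: dioxirane α-hydroxylation of the enolised triketone (Rubottom-type enol epoxidation) gives the achiral, mirror-symmetric ketol 4; the chiral divalent-copper bis(oxazoline) Lewis acid then chelates the tertiary hydroxyl and the freely rotating acetyl carbonyl (the ring carbonyls cannot reach a coplanar chelate), and one of the two enantiotopic ring acyl carbons shifts 1,2 onto the acetyl carbon (α-ketol/acyloin rearrangement with ring expansion), so the choice of migrating arm inside the C2-symmetric ligand pocket sets the new C(OH)(CH3) centre as S; the shift is driven by release of the strained triacyl carbinol and by enolisation of the new 1,2-dione to the diosphenol; the closest known reaction types are the copper–bis(oxazoline)-catalysed enantioselective α-ketol rearrangement of β-hydroxy-α-dicarbonyls and the ring-expanding acyloin rearrangement of 1-acylcycloalkanols, with acyl migration itself precedented in the humulone to isohumulone ketol shift.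

Step 3
Reactants: 5 (6S)-2,6-dihydroxy-6-methylcyclohex-2-ene-1,5-dione; 6 butanoyl chloride
Product: 8 (1S)-3-hydroxy-1-methyl-2,6-dioxocyclohex-3-en-1-yl butanoate, via bis-butanoate 7 (not isolated)
Conditions: PrCOCl (2.3 equiv), pyridine, DMAP (10 mol%), CH2Cl2, 0 °C → rt; then MeOH, imidazole, rt
Reagents that add atoms: none
Why: DMAP-catalysed acylation esterifies both hydroxyls, and the much more electrophilic enol ester is then methanolysed selectively while the hindered tertiary butanoate stays; C7 is untouched and, once acylated, can no longer undergo ketol shifts.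

Step 4
Reactants: 9 2,3-dihydrofuran
Product: 11 4,5-dihydrofuran-2-carbaldehyde, via 5-lithio-2,3-dihydrofuran 10 (not isolated)
Conditions: t-BuLi, THF, −78 → 0 °C; DMF, −78 °C; H2O
Reagents that add atoms: N,N-dimethylformamide (DMF), CN(C)C=O
Why: α-Lithiation of the cyclic enol ether at the vinylic carbon next to oxygen and Bouveault-type formylation of the vinyllithium with DMF; no stereocentre is formed.

Step 5
Reactants: 8 (1S)-3-hydroxy-1-methyl-2,6-dioxocyclohex-3-en-1-yl butanoate; 11 4,5-dihydrofuran-2-carbaldehyde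
Product: 14 (1S)-4-[(4,5-dihydrofuran-2-yl)(methoxy)methyl]-3-hydroxy-1-methyl-2,6-dioxocyclohex-3-en-1-yl butanoate, via trimethylsilyl enol ether 12 (not isolated), via dimethyl acetal 13 (not isolated)
Conditions: 8, TMSOTf (1.1 equiv), i-Pr2NEt (1.1 equiv), CH2Cl2, −78 → 0 °C; separately 11, MeOSiMe3 (2.2 equiv), TMSOTf (5 mol%), CH2Cl2, −78 °C; combine, TMSOTf (0.5 equiv), −78 °C; aq. NaHCO3
Reagents that add atoms: methoxytrimethylsilane, CO[Si](C)(C)C
Why: One-pot enol silane formation and Mukaiyama-type addition to an acetal made in the flask: the 2-siloxy enone is nucleophilic only at C4a (the enol carbon of the 1,2-dione), and the 1-methoxy-2-alkoxyallyl cation from 13 is attacked at its oxocarbenium carbon, which puts OMe on C4 and keeps the C3 ketone and the side-chain hydroxyl masked together as the cyclic enol ether; the new C4 centre forms as a mixture of epimers and is erased in step 6.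

Step 6
Reactants: 14 (1S)-4-[(4,5-dihydrofuran-2-yl)(methoxy)methyl]-3-hydroxy-1-methyl-2,6-dioxocyclohex-3-en-1-yl butanoate
Product: 16 (7S)-5-hydroxy-3-(3-hydroxypropyl)-4-methoxy-7-methyl-6,8-dioxo-7,8-dihydro-6H-isochromen-7-yl butanoate, via enaminone 15 (not isolated)
Conditions: Me2NCH(OMe)2 (1.2 equiv), toluene, rt; then 1 M HCl, THF, 0 °C → rt
Reagents that add atoms: N,N-dimethylformamide dimethyl acetal, CN(C)C(OC)OC; water, O
Why: The amide acetal condenses at C8a, the only remaining activated methylene, and aqueous acid then hydrolyses the cyclic enol ether to the 5-hydroxy ketone and closes the pyran by addition–elimination of the ketone enol oxygen on the enaminone (chromone/4-pyranone-type cyclodehydration of a 1,5-dicarbonyl); C4 becomes sp2, and C7 is unaffected because it is quaternary and acylated.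

**Compound list**
1 | succinic anhydride | O=C1CCC(=O)O1 | starting material
2 | isopropenyl acetate | CC(=C)OC(C)=O | starting material
3 | 2-acetylcyclopentane-1,3-dione (enol form) | CC(=O)C1=C(O)CCC1=O | intermediate
4 | 2-acetyl-2-hydroxycyclopentane-1,3-dione | CC(=O)C1(O)C(=O)CCC1=O | intermediate
5 | (6S)-2,6-dihydroxy-6-methylcyclohex-2-ene-1,5-dione | O[C@@]1(C)C(=O)CC=C(O)C1=O | intermediate
6 | butanoyl chloride | CCCC(Cl)=O | starting material
7 | (1S)-3-(butanoyloxy)-1-methyl-2,6-dioxocyclohex-3-en-1-yl butanoate | CCCC(=O)O[C@@]1(C)C(=O)CC=C(OC(=O)CCC)C1=O | intermediate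
8 | (1S)-3-hydroxy-1-methyl-2,6-dioxocyclohex-3-en-1-yl butanoate | CCCC(=O)O[C@@]1(C)C(=O)CC=C(O)C1=O | intermediate
9 | 2,3-dihydrofuran | C1CC=CO1 | starting material
10 | 5-lithio-2,3-dihydrofuran | [Li]C1=CCCO1 | intermediate
11 | 4,5-dihydrofuran-2-carbaldehyde | O=CC1=CCCO1 | intermediate
12 | (1S)-1-methyl-2,6-dioxo-3-[(trimethylsilyl)oxy]cyclohex-3-en-1-yl butanoate | CCCC(=O)O[C@@]1(C)C(=O)CC=C(O[Si](C)(C)C)C1=O | intermediate
13 | 2-(dimethoxymethyl)-4,5-dihydrofuran | COC(OC)C1=CCCO1 | intermediate
14 | (1S)-4-[(4,5-dihydrofuran-2-yl)(methoxy)methyl]-3-hydroxy-1-methyl-2,6-dioxocyclohex-3-en-1-yl butanoate (epimers at the methoxy carbon) | CCCC(=O)O[C@@]1(C)C(=O)CC(C(OC)C2=CCCO2)=C(O)C1=O | intermediate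
15 | (1S)-4-[(4,5-dihydrofuran-2-yl)(methoxy)methyl]-5-[(dimethylamino)methylidene]-3-hydroxy-1-methyl-2,6-dioxocyclohex-3-en-1-yl butanoate | CCCC(=O)O[C@@]1(C)C(=O)C(=CN(C)C)C(C(OC)C2=CCCO2)=C(O)C1=O | intermediate
16 | (7S)-5-hydroxy-3-(3-hydroxypropyl)-4-methoxy-7-methyl-6,8-dioxo-7,8-dihydro-6H-isochromen-7-yl butanoate | CCCC(=O)O[C@@]1(C)C(=O)C2=COC(CCCO)=C(OC)C2=C(O)C1=O | target

**Step count**
Total steps: 6. Longest linear sequence: 5 (steps 1, 2, 3, 5, 6); step 4 is a one-step side branch.

**Steps most likely to fail**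

Step 2 (the proposed ring expansion). Possible failures:
- a 1,2-acetyl shift onto a ring carbonyl, giving the isomeric cyclopentane-1,2-dione;
- further ketol contraction of 5;
- catalyst inhibition by the chelating diosphenol product;
- a racemic background reaction or low selectivity.

Compound 5 should be acylated promptly, since only the free ketol can revert. Fallback with known chemistry: set out from 4 and run the classical non-asymmetric acyloin rearrangement (heat with Al(O-i-Pr)3 in toluene) to racemic 2,6-dihydroxy-6-methylcyclohex-2-ene-1,5-dione F1. Resolve it by preparative chromatography on a chiral stationary phase and return to the route at 5. Stereocontrol then comes from resolution rather than catalysis.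

Step 5 (C4–C4a bond). Possible failures:
- attack at the ring terminus of the alkoxyallyl cation;
- oligomerisation of the enol-ether acetal;
- low nucleophilicity of the 2-siloxy enone.

Fallback: set out from 8 and use an alkynyl acetal, whose propargylic oxocarbenium ion has no competing nucleophilic site. The acetal, tert-butyl[(5,5-dimethoxypent-3-yn-1-yl)oxy]dimethylsilane F2, is made from commercial tert-butyl(but-3-yn-1-yloxy)dimethylsilane with n-BuLi, then HC(OMe)3 and BF3·OEt2. The same TMSOTf/i-Pr2NEt conditions give the propargylic methyl ether (1S)-4-[5-{[tert-butyl(dimethyl)silyl]oxy}-1-methoxypent-2-yn-1-yl]-3-hydroxy-1-methyl-2,6-dioxocyclohex-3-en-1-yl butanoate F3. Me2NCH(OMe)2 converts it into the enaminone F4. (Ph3P)AuNTf2 (monovalent gold, 5 mol%) in wet CH2Cl2 with AcOH hydrolyses the enaminone, closes the ring by 6-exo-dig addition of the enol oxygen to the alkyne, and the acid moves the exocyclic double bond into the ring. This gives the silyl ether of the target, (7S)-3-(3-{[tert-butyl(dimethyl)silyl]oxy}propyl)-5-hydroxy-4-methoxy-7-methyl-6,8-dioxo-7,8-dihydro-6H-isochromen-7-yl butanoate F5. HF·pyridine returns to the route at 16.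

Step 6 (one-carbon insertion and pyran closure). Possible failures:
- O-methylation of the C5 enol by the amide acetal;
- base-induced loss of methanol from 14;
- equilibration of the free hydroxypropyl chain to a spiroketal under acid.

The conjugated, pyrylium-like azaphilone chromophore is expected to be the thermodynamic product, but this is not proven. Fallback: set out from 14 and use a protected, staged closure. AcOH/H2O/THF hydrolyses only the enol ether, giving the lactol (1S)-3-hydroxy-4-[(2-hydroxyoxolan-2-yl)(methoxy)methyl]-1-methyl-2,6-dioxocyclohex-3-en-1-yl butanoate F6. TBSCl/imidazole traps the open chain as the bis-silyl keto ether F7, silylated on the primary and the enol oxygen. Me2NCH(OMe)2 then gives the enaminone F8, in which neither O-methylation nor enolate-driven elimination can occur. Anhydrous CF3CO2H in CH2Cl2 closes the pyran to the bis-silyl ether (7S)-5-{[tert-butyl(dimethyl)silyl]oxy}-3-(3-{[tert-butyl(dimethyl)silyl]oxy}propyl)-4-methoxy-7-methyl-6,8-dioxo-7,8-dihydro-6H-isochromen-7-yl butanoate F9. HF·pyridine removes both silyl groups under non-equilibrating conditions and returns to the route at 16.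

Further compounds
F1 | step 2 | racemic 2,6-dihydroxy-6-methylcyclohex-2-ene-1,5-dione | OC1(C)C(=O)CC=C(O)C1=O
F2 | step 5 | tert-butyl[(5,5-dimethoxypent-3-yn-1-yl)oxy]dimethylsilane | COC(OC)C#CCCO[Si](C)(C)C(C)(C)C
F3 | step 5 | (1S)-4-[5-{[tert-butyl(dimethyl)silyl]oxy}-1-methoxypent-2-yn-1-yl]-3-hydroxy-1-methyl-2,6-dioxocyclohex-3-en-1-yl butanoate | CCCC(=O)O[C@@]1(C)C(=O)CC(C(OC)C#CCCO[Si](C)(C)C(C)(C)C)=C(O)C1=O
F4 | step 5 | (1S)-4-[5-{[tert-butyl(dimethyl)silyl]oxy}-1-methoxypent-2-yn-1-yl]-5-[(dimethylamino)methylidene]-3-hydroxy-1-methyl-2,6-dioxocyclohex-3-en-1-yl butanoate | CCCC(=O)O[C@@]1(C)C(=O)C(=CN(C)C)C(C(OC)C#CCCO[Si](C)(C)C(C)(C)C)=C(O)C1=O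
F5 | step 5 | (7S)-3-(3-{[tert-butyl(dimethyl)silyl]oxy}propyl)-5-hydroxy-4-methoxy-7-methyl-6,8-dioxo-7,8-dihydro-6H-isochromen-7-yl butanoate | CCCC(=O)O[C@@]1(C)C(=O)C2=COC(CCCO[Si](C)(C)C(C)(C)C)=C(OC)C2=C(O)C1=O
F6 | step 6 | (1S)-3-hydroxy-4-[(2-hydroxyoxolan-2-yl)(methoxy)methyl]-1-methyl-2,6-dioxocyclohex-3-en-1-yl butanoate | CCCC(=O)O[C@@]1(C)C(=O)CC(C(OC)C2(O)CCCO2)=C(O)C1=O
F7 | step 6 | (1S)-4-[5-{[tert-butyl(dimethyl)silyl]oxy}-1-methoxy-2-oxopentyl]-3-{[tert-butyl(dimethyl)silyl]oxy}-1-methyl-2,6-dioxocyclohex-3-en-1-yl butanoate | CCCC(=O)O[C@@]1(C)C(=O)CC(C(OC)C(=O)CCCO[Si](C)(C)C(C)(C)C)=C(O[Si](C)(C)C(C)(C)C)C1=O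
F8 | step 6 | (1S)-4-[5-{[tert-butyl(dimethyl)silyl]oxy}-1-methoxy-2-oxopentyl]-3-{[tert-butyl(dimethyl)silyl]oxy}-5-[(dimethylamino)methylidene]-1-methyl-2,6-dioxocyclohex-3-en-1-yl butanoate | CCCC(=O)O[C@@]1(C)C(=O)C(=CN(C)C)C(C(OC)C(=O)CCCO[Si](C)(C)C(C)(C)C)=C(O[Si](C)(C)C(C)(C)C)C1=O
F9 | step 6 | (7S)-5-{[tert-butyl(dimethyl)silyl]oxy}-3-(3-{[tert-butyl(dimethyl)silyl]oxy}propyl)-4-methoxy-7-methyl-6,8-dioxo-7,8-dihydro-6H-isochromen-7-yl butanoate | CCCC(=O)O[C@@]1(C)C(=O)C2=COC(CCCO[Si](C)(C)C(C)(C)C)=C(OC)C2=C(O[Si](C)(C)C(C)(C)C)C1=O
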